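Readings and results stem from a simulated flask with constants of no real substance; noise was put on by code.

The starting material is what I follow through four flasks that differ in how the charge goes in.

| flask | starting material | first nucleophile | solid second nucleophile | temperature | remark | time |
|---|---|---|---|---|---|---|
| larch | 0.052 M | 4 equiv | 4 equiv | 110 °C | run made earlier |  |
| maple | 0.10 M | 4 equiv | 4 equiv | 110 °C | run made earlier |  |
| red | 0.052 M | 4.00 equiv (in portions, 4, over 5.0 min) | 4.00 equiv | 110 °C | first portion at the start, last at 5.0 min | 12 min |
| blue | 0.052 M (fed, over 5.0 min) | 4.00 equiv | 4.00 equiv |  | the addition at 80 °C, then warmed to 110 °C; the feed brings no volume worth counting | 12 min |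
| violet | 0.052 M (fed, over 5.0 min) | 4.00 equiv | 4.00 equiv | 110 °C | all else is in the flask from the start; the feed brings no volume worth counting | 12 min |
| teal | 0.052 M | 4.00 equiv | 4.00 equiv | 110 °C | everything together at the start | 12 min |

- larch (time / min: target / %, starting material / %): 0.833: 7.1, 80.7; 2.50: 13.6, 52.9; 5.00: 20.9, 33.8; 8.00: 24.9, 19.3
- maple (time / min: target / %, starting material / %): 0.250: 2.7, 89.9; 0.667: 7.1, 77.1; 1.50: 13.1, 58.7; 4.00: 19.8, 31.6

(readings scatter by 1 percentage point)

- the numbers in the tables scatter with a standard deviation of 1 percentage point
- at the start none of the solid second nucleophile is in solution
- the earlier runs do not show what temperature does; that part of a forecast is a guess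

* the flask with the highest amount of target, in percent of the starting material charged ("all alike" if they lie within 1.5 percentage points) (red / blue / violet / teal / all alike)
* final target, as a percentage of the starting material charged, in red
* final target, as a percentage of the starting material charged, in blue
* final target, as a percentage of the starting material charged, in violet
* final target, as a percentage of the starting material charged, in teal

**An odd pair.** Up to the last reading, the mean first-order constant is 0.206 min⁻¹ in larch and 0.288 min⁻¹ in maple. So a loss of higher order is at work, and it ought to cost maple more target. Yet target per reacted starting material reads 0.309 in larch and 0.289 in maple.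

**Two roads.** I let the starting material leave by a first-order and a second-order road. I call its amount, as a fraction of larch's charge, the fill. The mean constant is then a straight line in the mean fill, which reads 0.491 in larch and 1.14 in maple. The slope is 0.126 min⁻¹ and the intercept 0.144 min⁻¹. Their ratio is the crossover fill, 1.14, the fill at which both roads run equally fast.

Integrating the rate in closed form, the first-order road carries the crossover times the logarithm of (crossover + starting fill) over (crossover + present fill). That is 53.9% of the charge in larch and 33.2% in maple. The second-order road takes 26.8% and 35.2%. Target per first-order share, the selectivity of that road, reads 0.462 and 0.596. So maple loses more and gets more from the rest, and the two changes cancel in the ratio.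

**My reckoning.** Teal is larch's recipe, so the integral leaves 10.4% of the starting material at 12 min and gives 28.6% target. At completion the second-order road holds 28.3%. The selectivity read lower in larch than in maple, at lower fill. Violet's feed spreads its starting material over 5.0 min, so its fill stays low while it goes in, and I expect violet below teal. Red doses the first nucleophile and blue is fed at 80 °C, so this reckoning does not place them.

**The forecast.** It names teal at 28%, then violet at 26.3%, red at 25.3% and blue at 24%, holding that “Selectivity therefore seems independent of time and concentration”. There it differs from me, who read the steady ratio as a cancellation.

**The result.** The leader is teal at 26.0%, then violet at 21.1%, red at 18.3% and blue at 16.3%. The forecast holds for teal and stands too high for violet, red and blue.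

    starting material → intermediate (k = 0.00230 s⁻¹, Ea = 98.0 kJ mol⁻¹)
    first nucleophile + intermediate → target (k = 0.330 M⁻¹ s⁻¹, Ea = 64.0 kJ mol⁻¹)
    second nucleophile + intermediate → other capture product (k = 4.40 M⁻¹ s⁻¹, Ea = 73.0 kJ mol⁻¹)
    solid second nucleophile ⇌ second nucleophile, rate k4*(cs4 - [second nucleophile]) while solid is left; crystals form when [second nucleophile] > cs4 (solubility = 35.0 mM, k = 0.00770 s⁻¹)
    2 starting material → homo dimer (k = 0.0230 M⁻¹ s⁻¹, Ea = 67.0 kJ mol⁻¹)
    (constants at 110 °C)

**Where target parts.** The crossover gives teal 28.3% on the second-order road, against 31.4% homo dimer stored at 120 min. From blue's 93.9% starting material at the end of its feed, it gives 29.1%, against 32.1% simulated. So homo dimer does not part these two flasks, but target does, by 9.7 percentage points. That gap comes in part from the low solubility of the second nucleophile together with the slowness of the solid's dissolving. With the slow dissolving taken away, the gap is 3.2 points.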